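Numbering the chain from the alkene terminus, the oxolane ring (O1, C11–C14) is traced back to a γ-lactone whose cis C13–O/C14–pentyl pair and C14–O1–C11 bridge are recognised as the oxygen-insertion product of a cis-2-pentyl-3-alkoxycyclobutanone. A bicarbonate-buffered peracid Baeyer–Villiger oxidation of that strained ketone places O1 between carbonyl carbon C11 and the more substituted C14 with retention, converting the four-membered carbocycle into the five-membered lactone in one operation. The precursor, (2S,3S)-2-pentyl-3-[(1R)-1-(2,4,6-triisopropylphenyl)ethoxy]cyclobutan-1-one, comes from a dichloroketene [2+2] cycloaddition to a Z enol ether of the chiral benzylic alcohol, which afterwards serves as the C13–OH protecting group until the last step.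

Key step: step 5

Assumption: the Z enol ether is taken to react through its s-trans conformer with the carbinol C–H in the enol ether plane and dichloroketene adding to the face remote from the aryl group; on this model the (R)-alcohol leads to the (2S,3S)-ketone, and should the sense prove opposite the (S)-alcohol would be used with no other change.

Step 1
Reactants: 1 (1R)-1-(2,4,6-triisopropylphenyl)ethanol; 2 trichloroethylene; 3 1-iodopentane
Product: 7 hept-1-yn-1-yl (1R)-1-(2,4,6-triisopropylphenyl)ethyl ether, via potassium alkoxide 4 (not isolated), via dichlorovinyl ether 5 (not isolated), via lithium alkynyl ether 6 (not isolated)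
Conditions: KH, THF, 0 → 20 °C; then 2, −50 → 20 °C; n-BuLi (2.4 equiv), −70 → −40 °C; then 3, HMPA, −40 → 20 °C
Reagents that add atoms: none
Why: Alkoxide addition to dichloroacetylene formed in situ from trichloroethylene, base-induced elimination with chlorine–lithium exchange to the lithium alkynyl ether, and SN2 C-alkylation of that acetylide by the primary iodide in HMPA form an established one-flask ynol ether synthesis from secondary alcohols, and the carbinol stereocentre is not involved.

Step 2
Reactants: 7 hept-1-yn-1-yl (1R)-1-(2,4,6-triisopropylphenyl)ethyl ether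
Product: 8 (Z)-hept-1-en-1-yl (1R)-1-(2,4,6-triisopropylphenyl)ethyl ether
Conditions: H2 (1 atm), Pd/BaSO4, pyridine, 20 °C
Reagents that add atoms: none
Why: Syn semihydrogenation of the alkyne on poisoned palladium should stop at the Z enol ether, whose geometry later fixes the cis ring relationship, and the hindered benzylic ether should not be hydrogenolysed under these basic conditions.

Step 3
Reactants: 8 (Z)-hept-1-en-1-yl (1R)-1-(2,4,6-triisopropylphenyl)ethyl ether; 9 trichloroacetyl chloride
Product: 11 (3R,4S)-2,2-dichloro-4-pentyl-3-[(1R)-1-(2,4,6-triisopropylphenyl)ethoxy]cyclobutan-1-one, via dichloroketene 10 (not isolated)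
Conditions: Zn–Cu couple, Et2O, slow addition of 9, 20 °C; filtered and used crude
Reagents that add atoms: none
Why: Zinc dechlorination of 9 liberates dichloroketene, which undergoes a thermal ketene–alkene [2+2] cycloaddition with the electron-rich enol ether, its carbonyl carbon bonding to the nucleophilic C14 and the CCl2 carbon to C13; suprafacial addition to the Z alkene sets C13 and C14 cis, and attack on the face remote from the triisopropylphenyl group sets their absolute configuration.

Step 4
Reactants: 11 (3R,4S)-2,2-dichloro-4-pentyl-3-[(1R)-1-(2,4,6-triisopropylphenyl)ethoxy]cyclobutan-1-one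
Product: 12 (2S,3S)-2-pentyl-3-[(1R)-1-(2,4,6-triisopropylphenyl)ethoxy]cyclobutan-1-one
Conditions: Zn–Cu couple, MeOH saturated with NH4Cl, 20 °C
Reagents that add atoms: none
Why: Reductive dehalogenation of the α,α-dichloroketone by zinc, with the zinc enolates protonated by the ammonium buffer, should remove both chlorines under nearly neutral conditions that spare the acid-labile ether and the epimerisable C14 centre.

Step 5
Reactants: 12 (2S,3S)-2-pentyl-3-[(1R)-1-(2,4,6-triisopropylphenyl)ethoxy]cyclobutan-1-one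
Product: 13 (4S,5S)-5-pentyl-4-[(1R)-1-(2,4,6-triisopropylphenyl)ethoxy]oxolan-2-one
Conditions: mCPBA, NaHCO3, CH2Cl2, 0 °C
Reagents that add atoms: mCPBA (3-chloroperoxybenzoic acid), O=C(OO)c1cccc(Cl)c1
Why: The peracid adds to the strained C11 carbonyl to give a Criegee adduct, after which C14 shifts with its bonding pair from C11 to the proximal peroxide oxygen, antiperiplanar to the breaking O–O bond, expelling 3-chlorobenzoate. This is the Baeyer–Villiger oxidation, well established for 2,3-disubstituted cyclobutanones from ketene–enol ether cycloadducts, which give cis-butanolides. The oxolanone ring arises by one-atom ring expansion through a 1,2-shift and not by a cyclisation, so both the O1–C11 and O1–C14 bonds are new and no ring-closure mode applies. No stereocentre is created: C14 migrates with retention and C13 is untouched, so the cis relation written in step 3 is carried over. The step needs regioselectivity (C14 rather than the C12 methylene) and chemoselectivity (no β-elimination of the C13 alkoxy group, no cleavage of the benzylic ether); the first should follow from the secondary versus primary migrating carbon, the second from the bicarbonate buffer and the low temperature that relief of four-ring strain permits.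

Step 6
Reactants: 13 (4S,5S)-5-pentyl-4-[(1R)-1-(2,4,6-triisopropylphenyl)ethoxy]oxolan-2-one; 14 1,3-dithiane
Product: 16 (4S,5S)-2-(1,3-dithian-2-yl)-5-pentyl-4-[(1R)-1-(2,4,6-triisopropylphenyl)ethoxy]oxolan-2-ol (both C2 anomers), via 2-lithio-1,3-dithiane 15 (not isolated)
Conditions: 14, n-BuLi, THF, −25 °C; then 13, −78 °C; AcOH, −78 °C
Reagents that add atoms: none
Why: 1,2-Addition of the dithiane anion (Corey–Seebach acyl anion equivalent) to the lactone carbonyl should stop at the tetrahedral alkoxide at −78 °C, and the cold acidic quench should give the hemiketal before enolisation or β-elimination of the C13 alkoxy group can compete, the anomeric mixture at C11 being converged in the next step.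

Step 7
Reactants: 16 (4S,5S)-2-(1,3-dithian-2-yl)-5-pentyl-4-[(1R)-1-(2,4,6-triisopropylphenyl)ethoxy]oxolan-2-ol
Product: 17 2-{(2R,4S,5S)-5-pentyl-4-[(1R)-1-(2,4,6-triisopropylphenyl)ethoxy]oxolan-2-yl}-1,3-dithiane
Conditions: Et3SiH (5 equiv), BF3·OEt2, CH2Cl2, −78 → −40 °C
Reagents that add atoms: none
Why: In this Lewis-acid-promoted silane reduction of a hemiketal (ionic hydrogenation through the cyclic oxocarbenium ion), hydride should be delivered inside the envelope conformer that holds the C13 alkoxy group pseudoaxial, that is on the face cis to that oxygen, so that the dithianyl group ends trans to the C13 oxygen and the C14 pentyl group (C11 R), while the tertiary hemiketal should ionise faster than the hindered secondary benzylic ether.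

Step 8
Reactants: 17 2-{(2R,4S,5S)-5-pentyl-4-[(1R)-1-(2,4,6-triisopropylphenyl)ethoxy]oxolan-2-yl}-1,3-dithiane
Product: 18 (2R,4S,5S)-5-pentyl-4-[(1R)-1-(2,4,6-triisopropylphenyl)ethoxy]oxolane-2-carbaldehyde
Conditions: MeI, CaCO3, MeCN–H2O (4:1), 45 °C; used crude
Reagents that add atoms: water, O
Why: S-Methylation of the dithiane and hydrolysis of the resulting sulfonium salt (alkylative dithioacetal hydrolysis) under carbonate buffering should unmask the aldehyde without acid, preserving the benzylic ether and the α-alkoxy stereocentre C11.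

Step 9
Reactants: 18 (2R,4S,5S)-5-pentyl-4-[(1R)-1-(2,4,6-triisopropylphenyl)ethoxy]oxolane-2-carbaldehyde; 19 9-bromonon-1-ene
Product: 21 (1R)-1-{(2R,4S,5S)-5-pentyl-4-[(1R)-1-(2,4,6-triisopropylphenyl)ethoxy]oxolan-2-yl}dec-9-en-1-ol, via non-8-enylmagnesium bromide 20 (not isolated)
Conditions: 19, Mg, Et2O, reflux; then 18, MgBr2·OEt2, CH2Cl2, −78 °C; aq. NH4Cl
Reagents that add atoms: none
Why: In this Grignard addition under Cram chelation control, magnesium should bridge the aldehyde oxygen and ring oxygen O1, and the nucleophile should attack C10 from the chelate face bearing the C11 hydrogen rather than C12, giving the threo (10R) alcohol.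

Step 10
Reactants: 21 (1R)-1-{(2R,4S,5S)-5-pentyl-4-[(1R)-1-(2,4,6-triisopropylphenyl)ethoxy]oxolan-2-yl}dec-9-en-1-ol; 22 tetradecanoyl chloride
Product: 23 (1R)-1-{(2R,4S,5S)-5-pentyl-4-[(1R)-1-(2,4,6-triisopropylphenyl)ethoxy]oxolan-2-yl}dec-9-en-1-yl tetradecanoate
Conditions: 22, pyridine, DMAP (cat.), CH2Cl2, 0 → 20 °C
Reagents that add atoms: none
Why: DMAP-catalysed O-acylation (nucleophilic acyl substitution) of the only free hydroxyl group should give the tetradecanoate with retention at C10, the C13 oxygen still being masked by the auxiliary.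

Step 11
Reactants: 23 (1R)-1-{(2R,4S,5S)-5-pentyl-4-[(1R)-1-(2,4,6-triisopropylphenyl)ethoxy]oxolan-2-yl}dec-9-en-1-yl tetradecanoate
Product: 24 (1R)-1-[(2R,4S,5S)-4-hydroxy-5-pentyloxolan-2-yl]dec-9-en-1-yl tetradecanoate (CNP0191164.1)
Conditions: CF3CO2H, CH2Cl2, 0 °C
Reagents that add atoms: none
Why: Acid-catalysed SN1/E1 cleavage of the benzylic ether should release the 1-(2,4,6-triisopropylphenyl)ethyl cation, which loses a proton to give the styrene, while the C13–O bond, the ester, the oxolane and the terminal alkene remain untouched at 0 °C.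

Compound list
1 | (1R)-1-(2,4,6-triisopropylphenyl)ethanol | C[C@@H](O)c1c(C(C)C)cc(C(C)C)cc1C(C)C | starting material
2 | trichloroethylene | ClC=C(Cl)Cl | starting material
3 | 1-iodopentane | CCCCCI | starting material
4 | potassium (1R)-1-(2,4,6-triisopropylphenyl)ethoxide | C[C@@H]([O-])c1c(C(C)C)cc(C(C)C)cc1C(C)C.[K+] | intermediate (not isolated)
5 | (E)-1,2-dichlorovinyl (1R)-1-(2,4,6-triisopropylphenyl)ethyl ether | Cl/C=C(/Cl)O[C@H](C)c1c(C(C)C)cc(C(C)C)cc1C(C)C | intermediate (not isolated)
6 | lithium 2-[(1R)-1-(2,4,6-triisopropylphenyl)ethoxy]ethynide | [Li]C#CO[C@H](C)c1c(C(C)C)cc(C(C)C)cc1C(C)C | intermediate (not isolated)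
7 | hept-1-yn-1-yl (1R)-1-(2,4,6-triisopropylphenyl)ethyl ether | CCCCCC#CO[C@H](C)c1c(C(C)C)cc(C(C)C)cc1C(C)C | intermediate
8 | (Z)-hept-1-en-1-yl (1R)-1-(2,4,6-triisopropylphenyl)ethyl ether | CCCCC/C=C\O[C@H](C)c1c(C(C)C)cc(C(C)C)cc1C(C)C | intermediate
9 | trichloroacetyl chloride | ClC(Cl)(Cl)C(=O)Cl | starting material
10 | dichloroketene | ClC(Cl)=C=O | intermediate (not isolated)
11 | (3R,4S)-2,2-dichloro-4-pentyl-3-[(1R)-1-(2,4,6-triisopropylphenyl)ethoxy]cyclobutan-1-one | O=C1C(Cl)(Cl)[C@H](O[C@H](C)c2c(C(C)C)cc(C(C)C)cc2C(C)C)[C@@H]1CCCCC | intermediate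
12 | (2S,3S)-2-pentyl-3-[(1R)-1-(2,4,6-triisopropylphenyl)ethoxy]cyclobutan-1-one | O=C1C[C@H](O[C@H](C)c2c(C(C)C)cc(C(C)C)cc2C(C)C)[C@@H]1CCCCC | intermediate
13 | (4S,5S)-5-pentyl-4-[(1R)-1-(2,4,6-triisopropylphenyl)ethoxy]oxolan-2-one | O=C1C[C@H](O[C@H](C)c2c(C(C)C)cc(C(C)C)cc2C(C)C)[C@H](CCCCC)O1 | intermediate
14 | 1,3-dithiane | C1CSCSC1 | starting material
15 | 2-lithio-1,3-dithiane | [Li]C1SCCCS1 | intermediate (not isolated)
16 | (4S,5S)-2-(1,3-dithian-2-yl)-5-pentyl-4-[(1R)-1-(2,4,6-triisopropylphenyl)ethoxy]oxolan-2-ol (both C2 anomers) | OC1(C2SCCCS2)C[C@H](O[C@H](C)c3c(C(C)C)cc(C(C)C)cc3C(C)C)[C@H](CCCCC)O1 | intermediate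
17 | 2-{(2R,4S,5S)-5-pentyl-4-[(1R)-1-(2,4,6-triisopropylphenyl)ethoxy]oxolan-2-yl}-1,3-dithiane | S1CCCSC1[C@H]2C[C@H](O[C@H](C)c3c(C(C)C)cc(C(C)C)cc3C(C)C)[C@H](CCCCC)O2 | intermediate
18 | (2R,4S,5S)-5-pentyl-4-[(1R)-1-(2,4,6-triisopropylphenyl)ethoxy]oxolane-2-carbaldehyde | O=C[C@H]1C[C@H](O[C@H](C)c2c(C(C)C)cc(C(C)C)cc2C(C)C)[C@H](CCCCC)O1 | intermediate
19 | 9-bromonon-1-ene | C=CCCCCCCCBr | starting material
20 | non-8-enylmagnesium bromide | C=CCCCCCCC[Mg]Br | intermediate (not isolated)
21 | (1R)-1-{(2R,4S,5S)-5-pentyl-4-[(1R)-1-(2,4,6-triisopropylphenyl)ethoxy]oxolan-2-yl}dec-9-en-1-ol | C=CCCCCCCC[C@@H](O)[C@H]1C[C@H](O[C@H](C)c2c(C(C)C)cc(C(C)C)cc2C(C)C)[C@H](CCCCC)O1 | intermediate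
22 | tetradecanoyl chloride | CCCCCCCCCCCCCC(=O)Cl | starting material
23 | (1R)-1-{(2R,4S,5S)-5-pentyl-4-[(1R)-1-(2,4,6-triisopropylphenyl)ethoxy]oxolan-2-yl}dec-9-en-1-yl tetradecanoate | C=CCCCCCCC[C@@H](OC(=O)CCCCCCCCCCCCC)[C@H]1C[C@H](O[C@H](C)c2c(C(C)C)cc(C(C)C)cc2C(C)C)[C@H](CCCCC)O1 | intermediate
24 | (1R)-1-[(2R,4S,5S)-4-hydroxy-5-pentyloxolan-2-yl]dec-9-en-1-yl tetradecanoate | C=CCCCCCCC[C@@H](OC(=O)CCCCCCCCCCCCC)[C@H]1C[C@H](O)[C@H](CCCCC)O1 | target

Total step count: 11. Longest linear sequence: 11 steps (1 to 24).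

Steps most likely to fail

First, step 7. The two sulfur atoms retard ionisation of the hemiketal, so ionisation of the benzylic auxiliary ether, sulfur participation in the cation, or erosion of the facial selectivity at C11 may compete. The fallback sets out from 13. Addition of vinylmagnesium bromide (THF, −78 °C, cold quench) should give the vinyl hemiketal (4S,5S)-2-ethenyl-5-pentyl-4-[(1R)-1-(2,4,6-triisopropylphenyl)ethoxy]oxolan-2-ol F1. Its allylic oxocarbenium ion should form already at −78 °C with Et3SiH/BF3·OEt2, and the same inside delivery of hydride should give (2R,4S,5S)-2-ethenyl-5-pentyl-4-[(1R)-1-(2,4,6-triisopropylphenyl)ethoxy]oxolane F2. Oxidative cleavage of the vinyl group (OsO4 cat., NaIO4, 2,6-lutidine, dioxane–H2O) then comes back to the route at aldehyde 18.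

Second, step 9. If chelation by magnesium is incomplete, Felkin-type addition competes and the facial selectivity at C10 falls. The fallback sets out from 18. Addition of 20 without the chelating additive is accepted to give 21 together with its C10 epimer (1S)-1-{(2R,4S,5S)-5-pentyl-4-[(1R)-1-(2,4,6-triisopropylphenyl)ethoxy]oxolan-2-yl}dec-9-en-1-ol F3. The mixture is oxidised (Dess–Martin periodinane, CH2Cl2) to the ketone 1-{(2R,4S,5S)-5-pentyl-4-[(1R)-1-(2,4,6-triisopropylphenyl)ethoxy]oxolan-2-yl}dec-9-en-1-one F4. Reduction with LiBH(s-Bu)3 (THF, −78 °C) under Felkin–Anh control, with the ring C–O bond anti to the incoming hydride, should then return the threo alcohol 21.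

Third, step 5. Migration of the C12 methylene may compete with that of C14, or the C13 alkoxy group may be lost by β-elimination from ketone or lactone. The fallback sets out from 11 and oxidises before dechlorination (mCPBA, NaHCO3, CH2Cl2, 0 °C). The CCl2 carbon cannot migrate and the electron-poor carbonyl adds peracid quickly, so only (4R,5S)-3,3-dichloro-5-pentyl-4-[(1R)-1-(2,4,6-triisopropylphenyl)ethoxy]oxolan-2-one F5 should form. Radical dechlorination (Bu3SnH, AIBN, toluene, 80 °C), which avoids an enolate that could expel the alkoxy group, comes back to the route at lactone 13.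

Further compounds
F1 | step 7 | (4S,5S)-2-ethenyl-5-pentyl-4-[(1R)-1-(2,4,6-triisopropylphenyl)ethoxy]oxolan-2-ol (both C2 anomers) | OC1(C=C)C[C@H](O[C@H](C)c2c(C(C)C)cc(C(C)C)cc2C(C)C)[C@H](CCCCC)O1
F2 | step 7 | (2R,4S,5S)-2-ethenyl-5-pentyl-4-[(1R)-1-(2,4,6-triisopropylphenyl)ethoxy]oxolane | C=C[C@H]1C[C@H](O[C@H](C)c2c(C(C)C)cc(C(C)C)cc2C(C)C)[C@H](CCCCC)O1
F3 | step 9 | (1S)-1-{(2R,4S,5S)-5-pentyl-4-[(1R)-1-(2,4,6-triisopropylphenyl)ethoxy]oxolan-2-yl}dec-9-en-1-ol | C=CCCCCCCC[C@H](O)[C@H]1C[C@H](O[C@H](C)c2c(C(C)C)cc(C(C)C)cc2C(C)C)[C@H](CCCCC)O1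
F4 | step 9 | 1-{(2R,4S,5S)-5-pentyl-4-[(1R)-1-(2,4,6-triisopropylphenyl)ethoxy]oxolan-2-yl}dec-9-en-1-one | C=CCCCCCCCC(=O)[C@H]1C[C@H](O[C@H](C)c2c(C(C)C)cc(C(C)C)cc2C(C)C)[C@H](CCCCC)O1
F5 | step 5 | (4R,5S)-3,3-dichloro-5-pentyl-4-[(1R)-1-(2,4,6-triisopropylphenyl)ethoxy]oxolan-2-one | O=C1C(Cl)(Cl)[C@H](O[C@H](C)c2c(C(C)C)cc(C(C)C)cc2C(C)C)[C@H](CCCCC)O1
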